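The data were computed on assumed constants, and the scatter is random.

Whatever happens in these flasks, the charge of Z stays accounted for: Z, J and X add up to it, with D taken as nil, and each J or X has set free one Q. Each reading therefore gives the quotient cJ·cQ/cZ, which is 5.35 mM in the winter run at 3.00 min and 4.82 mM in the autumn run at 20.0 min. This ionisation quotient, read as the pre-equilibrium constant of Z <-> J + Q, is the quantity carried here.

| flask | Z | G | remark | time |
|---|---|---|---|---|
| winter | 0.089 M | 3 equiv | the very flask that is asked about, followed so far |  |
| autumn | 0.089 M | 2 equiv | run made earlier |  |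
| flask | 0.089 M | 3.00 equiv |  | 25 min |

| run | time / min | J / % | X / % |
|---|---|---|---|
| winter | 0.250 | 10.3 | 0.8 |
| winter | 0.500 | 15.5 | 1.2 |
| winter | 1.33 | 17.4 | 7.2 |
| winter | 3.00 | 13.9 | 16.3 |
| winter | 8.00 | 6.7 | 36.6 |
| autumn | 0.250 | 11.0 | 1.5 |
| autumn | 0.667 | 16.8 | 2.1 |
| autumn | 2.00 | 15.7 | 10.1 |
| autumn | 6.00 | 9.0 | 28.4 |
| autumn | 20.0 | 2.8 | 63.1 |

(scatter of a reading: 0.5 percentage points)

* the best time, 25 min at the latest, for J
* the amount of J, in percent of the Z charged, at that time

- in percentages every species weighs as the Z in it: one D counts as two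
- as a solid, counted per litre of solution: G
- steps thought possible: Z <-> J + Q; L + J -> X; 2 Z -> D; G <-> L
- at the start none of G is in solution

Time comes first. While X is still nil, cJ equals cQ, and the autumn quotient then gives an estimated ceiling for J of 20.7% of the Z charged in this flask. X then takes its share, so J should top early and below that ceiling. The winter run reads 17.4% at 1.33 min and 6.7% at 8.00 min, and the autumn run reads 2.8% at 20.0 min. More G should matter little early on: at 0.250 min, J reads 11.0% with 2 equiv of G and 10.3% with 3 equiv. A larger charge of Z should lower the share of J, since cQ rises with cJ while the quotient stays.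

The forecast gives 17.9% at 1 min, “a single early maximum near 1 min”.

The flask gives 18.1% of J at 0.956 min.

    Z ⇌ J + Q (K = 0.00555 M, k = 0.00801 s⁻¹)
    L + J → X (k = 2.00 M⁻¹ s⁻¹)
    2 Z → D (k = 1.11 × 10⁻⁴ M⁻¹ s⁻¹)
    G ⇌ L, rate k4*(cs4 - [L]) while solid is left; crystals form when [L] > cs4 (solubility = 4.60 mM, k = 0.0550 s⁻¹)

At that top the flask holds J below the estimated ceiling of 20.7%, with 4.21% of X already formed, and at 6.99 min the half-life of J against capture by L is 1.6 min, short against the 25 min allowed. For a neighbouring flask, the same recipe with 0.36 M of Z, the same quotient puts the estimated ceiling at 10.9%, and the highest J of that neighbouring flask is 10.7%.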